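If grey and amber are to count as equal, feeding the partner must spare less than 2 percentage points of open intermediate, so turn the question round and ask what that demands of the numbers.

| setting | Friday's | Monday's | Tuesday's | Wednesday's | amber | grey | teal | violet |
|---|---|---|---|---|---|---|---|---|
| substrate | 0.010 M | 0.010 M | 0.010 M | 0.0050 M | 0.010 M | 0.010 M | 0.010 M | 0.010 M |
| partner | 0.015 M | 0.0075 M | 0.011 M | 0.015 M | 0.0150 M | 0.0150 M (fed, over 10.0 h) | 0.0150 M | 0.0150 M |
| remark | run made earlier | run made earlier | run made earlier | run made earlier | everything together in a closed stirred flask, run for 10 h | all but partner at the start; partner goes in evenly over 10.0 h, the run ends at 10 h | a single well-mixed tank run continuously and read at steady state, 10 h in it on average | a single well-mixed tank run continuously and read at steady state, 50.0 h in it on average |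
| time |  |  |  |  | 10 h | 10 h |  |  |

- Friday's (time / h: open intermediate / %, target / %): 0.500: 6.5, 0; 1.50: 17.1, 0.5; 3.00: 28.3, 1.4; 4.00: 34.5, 1.0; 6.00: 39.9, 3.0; 8.00: 41.6, 4.2; 10.0: 43.1, 5.6
- Monday's (time / h: open intermediate / %, target / %): 0.833: 10.6, 0.1; 1.50: 16.5, 0; 2.50: 26.1, 0; 3.00: 28.7, 0; 4.00: 34.1, 1.1; 5.00: 38.4, 0.5; 6.00: 41.6, 1.4
- Tuesday's (time / h: open intermediate / %, target / %): 0.333: 5.2, 0; 1.00: 12.2, 0; 1.50: 17.3, 0; 2.50: 24.8, 0.6; 4.00: 33.2, 0.8; 5.00: 38.0, 2.1; 6.00: 40.3, 3.3
- Wednesday's (time / h: open intermediate / %, target / %): 1.33: 15.6, 0.2; 2.50: 25.9, 0.2; 4.00: 33.2, 0.8; 5.00: 35.4, 1.7; 6.00: 40.3, 4.1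

(readings scatter by 0.5 percentage points)

- the stated concentrations are those of everything mixed, before any reaction; amounts are the same in each set-up
- the numbers in the tables scatter by 0.5 percentage points (one standard deviation)
- the feed brings no volume worth counting
- the earlier runs were made in a closed, stirred flask

* the set-up with the highest amount of open intermediate at the outlet or at the end, in percent of the substrate put in ("none" if the first two lie within 2 percentage points) (amber / grey / teal / violet / none)
* amount of open intermediate at the outlet or at the end, in percent of the substrate put in, amber
* amount of open intermediate at the outlet or at the end, in percent of the substrate put in, grey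
* amount of open intermediate at the outlet or at the end, in percent of the substrate put in, teal
* amount of open intermediate at the outlet or at the end, in percent of the substrate put in, violet

Start from Friday's run, which is amber's recipe: at 10.0 h it reads 43.1 % open intermediate and 5.6 % target. Freeze the intermediate curve, since at 6.00 h Monday's run reads 41.6 % against Friday's 39.9 % with half the partner. Monday's target there is about half of Friday's, so treat the drain as pseudo-first-order in intermediate, its rate constant proportional to partner. Hold partner at its full charge in amber, let it rise evenly in grey, and ignore its consumption in both. Friday's run has no reading at 5.00 h, half the dosing time, so borrow Tuesday's 38.0 % from the frozen curve. Apply Simpson's rule to start, middle and end, taking zero intermediate at the start and Friday's last reading at the end, and weight by time over dosing time: this gives 0.610. Call this the kept exposure: the integral of intermediate times partner in a recipe, as a fraction of that integral in amber.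

Equality needs a kept exposure above 0.643, and grey stands lower, though narrowly. My reckoning therefore spares 2.2 points and puts grey near 45.3 %, ahead of amber by more than the margin.

The forecast gives amber 43.5 %, grey 44.9 %, teal 33.6 %, violet 33.7 %, and names none: “Grey and amber lie within 2 points”. Its gap of 1.4 points is smaller than mine.

The flask gives amber 43.0 %, grey 46.8 %, teal 33.3 %, violet 27.9 %: best is grey, by 3.8 points. At 10.0 h grey's target plus over-reaction product stands at 0.454 of amber's, less than the kept exposure of 0.610.

    partner → second intermediate (k = 2.60 × 10⁻⁵ s⁻¹)
    open intermediate + second intermediate ⇌ target (K = 35.0 M⁻¹, k = 0.00240 M⁻¹ s⁻¹)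
    target → over-reaction product (k = 3.80 × 10⁻⁵ s⁻¹)
    substrate ⇌ open intermediate (K = 1.20, k = 3.90 × 10⁻⁵ s⁻¹)

Take a neighbour flask, amber with 0.0060 M partner from the start: its kept exposure is 0.400, lower than grey's 0.610. Its target plus over-reaction product stands at 0.425 of amber's, with 47.3 % open intermediate.

(All runs were generated by integration with made-up constants, noise included.)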